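**Assumption:** the target, 3,6-dibromo-2-(2,4-dibromophenoxy)phenol, has no stereocentre and no hindered axis because the diaryl ether rotates freely. It is therefore achiral, and "single enantiomer" needs no stereocontrol.

## Retrosynthetic overview
1. Cut the ether bond between oxygen and ring B. This gives 3,6-dibromo-o-benzoquinone and (2,4-dibromophenyl)boronic acid, joined by a new copper-catalysed, redox-neutral reductive O-arylation.
2. The quinone comes from 3,6-dibromocatechol, then 3,6-dibromo-2-methoxyphenol, then 2,5-dibromoanisole. The second oxygen is put in at the C–H between OMe and Br by metalation, borylation and oxidation.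
3. The boronic acid comes from 2,4-dibromo-1-iodobenzene by selective I/Mg exchange.
4. No ring is formed. Both benzene rings are bought with all four bromines in place, ring A is oxidised first, and the ether bond is made last.

## Route

Step 1
Reactants: 1 2,5-dibromoanisole
Product: 4 3,6-dibromo-2-methoxyphenol, via (3,6-dibromo-2-methoxyphenyl)lithium 2 (not isolated), via lithium (3,6-dibromo-2-methoxyphenyl)triisopropoxyborate 3 (not isolated)
Conditions: B(OiPr)3 (1.5 equiv) present from the start, commercial LDA solution (1.2 equiv, slow addition), THF, −78 °C, 1 h; then AcOH, 30% aq H2O2, 0 °C → rt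
Reagents that add atoms: lithium diisopropylamide [Li]N(C(C)C)C(C)C (Li in 2 and 3 only); triisopropyl borate CC(C)OB(OC(C)C)OC(C)C (atoms in 3 only); hydrogen peroxide OO (the new O of 4)
Why: Directed ortho-metalation removes the most acidic H, the one flanked by OMe and Br; the in-situ borate trap catches 2 before benzyne loss or halogen dance, and the C–B bond is then oxidised to C–OH under non-basic conditions that avoid protodeboronation.

Step 2
Reactants: 4 3,6-dibromo-2-methoxyphenol
Product: 5 3,6-dibromobenzene-1,2-diol (3,6-dibromocatechol)
Conditions: BBr3 (2.2 equiv), CH2Cl2, −78 °C → rt; H2O quench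
Reagents that add atoms: none
Why: This is a standard Lewis-acid aryl methyl ether cleavage, and the aryl bromides are inert to BBr3.

Step 3
Reactants: 5 3,6-dibromobenzene-1,2-diol
Product: 6 3,6-dibromocyclohexa-3,5-diene-1,2-dione (3,6-dibromo-o-benzoquinone)
Conditions: Ag2O (2.5 equiv), anhydrous Na2SO4, CH2Cl2, 0 °C → rt, dark, 30 min; filter through Celite, concentrate below 20 °C, use the same day
Reagents that add atoms: none
Why: Silver(I) oxide dehydrogenates catechols to o-quinones under neutral, nucleophile-free conditions; only filtration is needed, and the 3,6-substituents slow Diels–Alder dimerisation.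

Step 4
Reactants: 7 2,4-dibromo-1-iodobenzene
Product: 10 (2,4-dibromophenyl)boronic acid, via (2,4-dibromophenyl)magnesium chloride 8 (not isolated), via dimethyl (2,4-dibromophenyl)boronate 9 (not isolated)
Conditions: iPrMgCl (1.05 equiv), THF, −40 °C, 1 h; B(OMe)3 (2 equiv), −40 °C → rt; 1 M HCl
Reagents that add atoms: isopropylmagnesium chloride CC(C)[Mg]Cl (Mg, Cl in 8 only); trimethyl borate COB(OC)OC; water O
Why: Halogen–magnesium exchange is much faster at C–I than at C–Br; the ortho-bromoaryl Grignard does not eliminate to the aryne at −40 °C, and it is borylated and hydrolysed in the usual way.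

Step 5
Reactants: 6 3,6-dibromocyclohexa-3,5-diene-1,2-dione; 10 (2,4-dibromophenyl)boronic acid
Product: 12 3,6-dibromo-2-(2,4-dibromophenoxy)phenol, via 3,6-dibromo-2-(2,4-dibromophenoxy)phenyl dihydrogen borate 11 (not isolated)
Conditions: CuTC (copper(I) thiophene-2-carboxylate, 10 mol %), 4,4′-di-tert-butyl-2,2′-bipyridine (12 mol %), 10 (1.5 equiv), 4 Å MS, CH2Cl2/THF 4:1, Ar (no O2), 0 °C → rt, 6 in CH2Cl2 added over 2 h; then 1 M HCl work-up
Reagents that add atoms: 10 (2,4-dibromophenyl)boronic acid OB(O)c1ccc(Br)cc1Br
Why: Proposed new method: an oxidant-free and base-free Chan–Lam-type coupling in which the o-quinone is both the oxygen partner and the two-electron oxidant – the ligated Cu(I) carboxylate binds the chelating, electron-poor quinone 6 and is oxidised by inner-sphere electron transfer to a Cu(II)–semiquinonate (valence tautomer of a Cu(III)–catecholate), the carboxylate bridges to boron and passes the aryl group of 10 to copper, C(aryl)–O reductive elimination from the Ar–Cu(III)–catecholate makes the diaryl ether bond and returns Cu(I), and the second oxygen is capped as borate 11, which water cleaves to 12; one quinone carries only two oxidising equivalents, so only one aryl group can be installed, 6 is C2v-symmetric, so either oxygen gives the same product, chelation keeps copper at the O,O edge away from C4/C5, and the neutral, nucleophile-free medium at or below rt leaves the four C–Br bonds untouched; closest known reaction types are Chan–Evans–Lam O-arylation of phenols with arylboronic acids under Cu(II)/O2, Cu(I)/o-quinone to Cu(II)–semiquinonate redox chemistry, and attack of organometal reagents at oxygen of hindered o-quinones.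

## Compound list
1 | 2,5-dibromoanisole (1,4-dibromo-2-methoxybenzene) | COc1cc(Br)ccc1Br | starting material
2 | (3,6-dibromo-2-methoxyphenyl)lithium | [Li]c1c(Br)ccc(Br)c1OC | intermediate
3 | lithium (3,6-dibromo-2-methoxyphenyl)triisopropoxyborate | [Li+].COc1c(Br)ccc(Br)c1[B-](OC(C)C)(OC(C)C)OC(C)C | intermediate
4 | 3,6-dibromo-2-methoxyphenol | COc1c(Br)ccc(Br)c1O | intermediate
5 | 3,6-dibromobenzene-1,2-diol | Oc1c(Br)ccc(Br)c1O | intermediate
6 | 3,6-dibromocyclohexa-3,5-diene-1,2-dione | O=C1C(Br)=CC=C(Br)C1=O | intermediate
7 | 2,4-dibromo-1-iodobenzene | Ic1ccc(Br)cc1Br | starting material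
8 | (2,4-dibromophenyl)magnesium chloride | Cl[Mg]c1ccc(Br)cc1Br | intermediate
9 | dimethyl (2,4-dibromophenyl)boronate | COB(OC)c1ccc(Br)cc1Br | intermediate
10 | (2,4-dibromophenyl)boronic acid | OB(O)c1ccc(Br)cc1Br | intermediate
11 | 3,6-dibromo-2-(2,4-dibromophenoxy)phenyl dihydrogen borate | OB(O)Oc1c(Br)ccc(Br)c1Oc1ccc(Br)cc1Br | intermediate
12 | 3,6-dibromo-2-(2,4-dibromophenoxy)phenol (achiral) | Oc1c(Br)ccc(Br)c1Oc1ccc(Br)cc1Br | target

## Step count and risks
Total step count: 5. Longest linear sequence: 4 steps (1 → 4 → 5 → 6 → 12). Step 4 is a one-step side branch.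

**Step 5 (the proposed new step).**
- Risks:
  - Boron-to-copper transfer may be slow for the ortho-bromo, electron-poor boronic acid.
  - The quinone may act as oxidant for biaryl homocoupling.
  - Conjugate C-arylation at C4 may compete.
  - The quinone may decay before it couples.
- Fallback (known chemistry): it sets out from 4 and 7 and comes back at 12. Iodide 7 is oxidised with mCPBA and TsOH·H2O in MeCN, and the iodine(III) species is captured with 1,3,5-trimethoxybenzene to give (2,4-dibromophenyl)(2,4,6-trimethoxyphenyl)iodonium tosylate F1. Phenol 4 with K2CO3 in toluene/THF at 40–60 °C is arylated by F1 without metal through ligand coupling at iodine(III). The electron-poor, ortho-substituted aryl group is transferred and the trimethoxyphenyl group stays on iodine. This gives 1,4-dibromo-2-(2,4-dibromophenoxy)-3-methoxybenzene F2. BBr3 in CH2Cl2 then cleaves the methyl ether to 12.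

**Step 3.**
- Risk: the electron-poor catechol may oxidise slowly on Ag2O, or the free quinone may dimerise or hydrate on concentration.
- Fallback: it sets out from 4 and comes back at 6, skipping 5. It uses oxidative demethylation of the guaiacol with NaIO4 in water/CH2Cl2 at 0 °C (Adler-type periodate oxidation). The quinone moves into the organic layer as it forms, and that layer is dried and fed directly into step 5. New compounds on this way: none F0.

**Step 1.**
- Risk: the ortho-bromoaryllithium may lose LiBr to give an aryne or start a halogen dance, and the doubly ortho-substituted boron species may protodeboronate.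
- Fallback: it sets out from 1 and comes back at 5, and uses no aryl–metal species. BBr3 in CH2Cl2 converts 1 into 2,5-dibromophenol F3. Magnesium-mediated ortho-formylation (MgCl2, Et3N, paraformaldehyde, MeCN, reflux; Casnati–Skattebøl) can only attack the single free ortho position and gives 3,6-dibromo-2-hydroxybenzaldehyde F4. Dakin oxidation (H2O2, aq NaOH, then acid) replaces CHO by OH to give 5.

## Further compounds
F1 | step 5 | (2,4-dibromophenyl)(2,4,6-trimethoxyphenyl)iodonium tosylate | COc1cc(OC)c([I+]c2ccc(Br)cc2Br)c(OC)c1.Cc1ccc(S(=O)(=O)[O-])cc1
F2 | step 5 | 1,4-dibromo-2-(2,4-dibromophenoxy)-3-methoxybenzene | COc1c(Br)ccc(Br)c1Oc1ccc(Br)cc1Br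
F0 | step 3 | none | none
F3 | step 1 | 2,5-dibromophenol | Oc1cc(Br)ccc1Br
F4 | step 1 | 3,6-dibromo-2-hydroxybenzaldehyde | O=Cc1c(O)c(Br)ccc1Br
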